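**Retrosynthetic overview**

1. The 6‑acetate and the free 3‑OH are set last. The butenolide ring is bought as 3‑bromofuran‑2(5H)‑one and joined at C12–C13 by B‑alkyl Suzuki coupling to a C11=C12 vinyl carbinol. The 9α‑OH/C11 unit comes from α‑face epoxidation of a C9 methylene group and one‑carbon homologation.
2. The C9 ketone goes back to a bicyclic dienedione: γ‑oxidation of the ring B enone brings in the C6 oxygen, hydride adds to C3 and C6 from the α face, and C8 is equilibrated.
3. Ring A of the dienedione is cut at C1–C2 and C3–C4. The two‑carbon unit C2–C3(=O), (trimethylsilyl)ketene, is stitched between the formyl carbon C1 and the isopropenyl carbon C4 of a monocyclic keto aldehyde (radical addition to the ketene carbonyl carbon, then enolate aldol addition and Peterson elimination).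
4. Enabling feature: in the keto aldehyde the electrophilic C1 (CHO on the quaternary, non‑enolisable C10) and the radical precursor C4 (isopropenyl on C5) sit on neighbouring ring B carbons, trans to each other and 1,4‑related through C10–C5. A two‑atom insert can therefore only close the six‑membered, trans‑fused ring A.
5. The keto aldehyde comes from (R)‑carvone (ring B and C5) by two α′‑functionalisations. Ring order: ring B (bought) → ring A (key step) → butenolide ring (bought, attached late).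

Key step: step 4

Remark on the chemistry: the target is read as 6β‑acetoxy‑3β,9α‑dihydroxylabd‑13‑en‑16,15‑olide (3S,5S,6R,8R,9R,10S; 5α‑H, 8α‑CH3, 10β‑CH3). Labdane/drimane numbering (ring A = C1–C5, C10; ring B = C5–C10) is used for all bicyclic compounds. (Trimethylsilyl)ketene and 3‑bromofuran‑2(5H)‑one are taken as purchasable.

**Route**

Step 1
Reactants: 1 (R)‑(−)‑carvone
Product: 2 (5R,6S)‑2,6‑dimethyl‑5‑(prop‑1‑en‑2‑yl)cyclohex‑2‑en‑1‑one (trans‑6‑methylcarvone; the minor 6‑epimer is carried along)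
Conditions: LiN(i‑Pr)2, THF, −78 °C; MeI, −78 → 0 °C
Reagents that add atoms: iodomethane CI
Why: Kinetic α′‑deprotonation of the enone and enolate alkylation should place the methyl group on the future C10, mainly anti to the isopropenyl group, and this centre is planarised again in step 2, so both epimers serve.

Step 2
Reactants: 2 (5R,6S)‑2,6‑dimethyl‑5‑(prop‑1‑en‑2‑yl)cyclohex‑2‑en‑1‑one
Product: 3 (5S,6R)‑6‑(hydroxymethyl)‑2,6‑dimethyl‑5‑(prop‑1‑en‑2‑yl)cyclohex‑2‑en‑1‑one
Conditions: LiN(i‑Pr)2, THF, −78 °C; CH2O (monomeric, THF), −78 °C; AcOH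
Reagents that add atoms: formaldehyde C=O
Why: Aldol addition of the tetrasubstituted lithium enolate to formaldehyde should occur anti to the neighbouring isopropenyl group, which sets the quaternary future C10 with CH3 cis and CH2OH (future C1) trans to isopropenyl.

Step 3
Reactants: 3 (5S,6R)‑6‑(hydroxymethyl)‑2,6‑dimethyl‑5‑(prop‑1‑en‑2‑yl)cyclohex‑2‑en‑1‑one
Product: 4 (1R,6S)‑1,3‑dimethyl‑2‑oxo‑6‑(prop‑1‑en‑2‑yl)cyclohex‑3‑ene‑1‑carbaldehyde
Conditions: Dess–Martin periodinane, CH2Cl2, 25 °C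
Reagents that add atoms: none
Why: Dess–Martin oxidation of the neopentyl primary alcohol should give the non‑enolisable β‑keto aldehyde under neutral conditions, without touching a stereocentre.

Step 4
Reactants: 4 (1R,6S)‑1,3‑dimethyl‑2‑oxo‑6‑(prop‑1‑en‑2‑yl)cyclohex‑3‑ene‑1‑carbaldehyde; 5 (trimethylsilyl)ketene
Product: 7 11‑nordrima‑1,7‑diene‑3,9‑dione (5α‑H; 10β‑CH3), via 2‑silyl aldol adduct 6 (not isolated)
Conditions: Fe(acac)3 (30 mol %), PhSiH2(Oi‑Pr), 5 (4 equiv), THF, 0 → 25 °C; then TsOH·H2O (cat.), 25 °C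
Reagents that add atoms: none
Why: Proposed new method: an iron hydride formed from Fe(acac)3 and the silane transfers a hydrogen atom to the CH2 terminus of the isopropenyl group, the nucleophilic tertiary C4 radical adds to the electrophilic carbonyl carbon of the silylketene (C3–C4; the other ketene carbon is shielded by Me3Si), divalent iron reduces the resulting α‑silyl‑α‑acyl radical to the enolate, and this enolate adds to the formyl group on C10 (C1–C2) and loses Me3SiO– in a Peterson elimination to give the C1=C2–C3=O enone. The closest known reaction types are the iron‑hydride HAT‑initiated radical–polar crossover annulation of isopropenyl‑bearing aldehydes with enones (Giese addition, then intramolecular aldol) and the one‑pot addition of carbon nucleophiles to (trimethylsilyl)ketene followed by Peterson olefination of aldehydes; new is only that a HAT‑generated radical is the partner of the ketene. Ring A closes in the aldol event by a 6‑(enolendo)‑exo‑trig addition, the only ring size possible because C1 and C4 are joined through C10–C5. No new stereocentre survives (C4 bears two methyl groups, C1 and C2 end sp2), and the trans ring fusion with 10β‑CH3 and 5α‑H follows from the trans arrangement of the CHO and isopropenyl groups fixed in 4. The step needs hydrogen‑atom transfer to the electron‑rich 1,1‑disubstituted alkene and not to the electron‑poor trisubstituted enone (secured by the polarity of the iron hydride, as with carvone itself), radical capture by the ketene before reduction (excess of 5), and aldol addition to the aldehyde and not to the hindered C9 ketone. The final acid treatment completes the elimination and converges any uncyclised α‑silyl ketone on 7 by desilylation and aldol condensation.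

Step 5
Reactants: 7 11‑nordrima‑1,7‑diene‑3,9‑dione
Product: 8 11‑nordrima‑1,7‑diene‑3,6,9‑trione
Conditions: Pd(OH)2/C (5 mol %), t‑BuOOH, K2CO3 (0.25 equiv), CH2Cl2, 4 °C
Reagents that add atoms: tert‑butyl hydroperoxide CC(C)(C)OO
Why: Palladium‑catalysed peroxide γ‑oxidation of an α,β‑enone to the ene‑1,4‑dione (allylic oxidation) should act only at C6, the sole γ‑CH2, since the ring A enone has no γ‑hydrogen; no stereocentre is formed and C5 should stay in the trans‑fused form.

Step 6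
Reactants: 8 11‑nordrima‑1,7‑diene‑3,6,9‑trione
Product: 9 3β,6β‑dihydroxy‑11‑nordrima‑1,7‑dien‑9‑one
Conditions: NaBH4, CeCl3·7H2O, MeOH, −78 → −40 °C
Reagents that add atoms: none
Why: Luche reduction should deliver hydride 1,2 to the C3 and C6 carbonyls from the α face, opposite the axial 4β‑ and 10β‑methyl groups (3β and 6β carbinols), while the C9 carbonyl between C8(CH3) and quaternary C10 is too hindered to react.

Step 7
Reactants: 9 3β,6β‑dihydroxy‑11‑nordrima‑1,7‑dien‑9‑one
Product: 10 3β‑(tert‑butyldimethylsilyloxy)‑6β‑hydroxy‑11‑nordrima‑1,7‑dien‑9‑one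
Conditions: TBSCl, imidazole, DMF, 0 → 25 °C
Reagents that add atoms: tert‑butyldimethylsilyl chloride CC(C)(C)[Si](C)(C)Cl
Why: Silyl ether formation should take place only at the pseudo‑equatorial 3β‑hydroxyl, because the axial 6β‑hydroxyl is shielded by the syn‑axial 4β‑ and 10β‑methyl groups.

Step 8
Reactants: 10 3β‑(tert‑butyldimethylsilyloxy)‑6β‑hydroxy‑11‑nordrima‑1,7‑dien‑9‑one
Product: 12 3β‑(tert‑butyldimethylsilyloxy)‑6β‑hydroxy‑11‑nordriman‑9‑one (8α‑CH3), via 8‑epimer 11 (not isolated)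
Conditions: H2 (1 atm), Pt/C, EtOAc, 25 °C; then DBU, toluene, 60 °C
Reagents that add atoms: none
Why: Heterogeneous hydrogenation saturates C1=C2 and C7=C8 (Pt rather than Pd to avoid redox isomerisation of the allylic C6 carbinol), and DBU then equilibrates C8 through the C9 enol to the equatorial 8α‑methyl epimer, which avoids the 1,3‑diaxial contact with the 10β‑methyl group.

Step 9
Reactants: 12 3β‑(tert‑butyldimethylsilyloxy)‑6β‑hydroxy‑11‑nordriman‑9‑one
Product: 13 3β‑(tert‑butyldimethylsilyloxy)drim‑9(11)‑en‑6β‑ol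
Conditions: Ph3P+CH3 Br−, KOt‑Bu, toluene, 90 °C
Reagents that add atoms: methyltriphenylphosphonium bromide C[P+](c1ccccc1)(c1ccccc1)c1ccccc1.[Br-]
Why: Wittig methylenation with the small ylide at raised temperature should convert the hindered C9 ketone into the exocyclic C9=C11 alkene, and transient enolisation does no harm because C8 is already the thermodynamic epimer.

Step 10
Reactants: 13 3β‑(tert‑butyldimethylsilyloxy)drim‑9(11)‑en‑6β‑ol
Product: 14 3β‑(tert‑butyldimethylsilyloxy)‑9α,11‑epoxydriman‑6β‑ol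
Conditions: mCPBA, NaHCO3, CH2Cl2, 0 °C
Reagents that add atoms: 3‑chloroperoxybenzoic acid OOC(=O)c1cccc(Cl)c1
Why: Prilezhaev epoxidation of the 1,1‑disubstituted alkene should occur from the α face, anti to the axial 10β‑methyl group, which sets C9 with the oxygen α and C11 β.

Step 11
Reactants: 14 3β‑(tert‑butyldimethylsilyloxy)‑9α,11‑epoxydriman‑6β‑ol
Product: 15 3β‑(tert‑butyldimethylsilyloxy)‑13,14,15,16‑tetranorlabd‑11‑ene‑6β,9α‑diol
Conditions: Me3S+ I−, n‑BuLi, THF, −10 → 25 °C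
Reagents that add atoms: trimethylsulfonium iodide C[S+](C)C.[I-]
Why: SN2 opening of the epoxide at its CH2 terminus (C11) by dimethylsulfonium methylide and loss of dimethyl sulfide (one‑carbon homologation of an epoxide to an allylic alcohol with the Corey–Chaykovsky reagent) should give the C11=C12 vinyl carbinol without breaking the C9–O bond, so C9 keeps its configuration.

Step 12
Reactants: 15 3β‑(tert‑butyldimethylsilyloxy)‑13,14,15,16‑tetranorlabd‑11‑ene‑6β,9α‑diol; 16 3‑bromofuran‑2(5H)‑one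
Product: 18 3β‑(tert‑butyldimethylsilyloxy)‑6β,9α‑dihydroxylabd‑13‑en‑16,15‑olide, via B‑alkyl‑9‑BBN adduct 17 (not isolated)
Conditions: 9‑BBN, THF, 25 °C; then 16, PdCl2(dppf) (cat.), AsPh3, Cs2CO3, DMF–H2O, 25 °C
Reagents that add atoms: none
Why: Anti‑Markovnikov hydroboration places boron on C12, and B‑alkyl Suzuki–Miyaura coupling with the alkenyl bromide forms C12–C13 with the butenolide ring already in place; no stereocentre is formed.

Step 13
Reactants: 18 3β‑(tert‑butyldimethylsilyloxy)‑6β,9α‑dihydroxylabd‑13‑en‑16,15‑olide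
Product: 19 6β‑acetoxy‑3β‑(tert‑butyldimethylsilyloxy)‑9α‑hydroxylabd‑13‑en‑16,15‑olide
Conditions: Ac2O, DMAP, pyridine, 50 °C
Reagents that add atoms: acetic anhydride CC(=O)OC(C)=O
Why: DMAP‑catalysed acetylation should esterify the secondary 6β‑hydroxyl, while the tertiary 9α‑hydroxyl between C8 and quaternary C10 stays free.

Step 14
Reactants: 19 6β‑acetoxy‑3β‑(tert‑butyldimethylsilyloxy)‑9α‑hydroxylabd‑13‑en‑16,15‑olide
Product: 20 6β‑acetoxy‑3β,9α‑dihydroxylabd‑13‑en‑16,15‑olide (target)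
Conditions: HF·pyridine, THF, 0 → 25 °C
Reagents that add atoms: none
Why: Fluoride‑mediated cleavage of the silyl ether (Si–F bond formation) should free the 3β‑hydroxyl, while the acetate, the tertiary alcohol and the butenolide are inert to HF·pyridine.

**Compound list**

1 | (R)‑(−)‑carvone, (5R)‑2‑methyl‑5‑(prop‑1‑en‑2‑yl)cyclohex‑2‑en‑1‑one | C1C=C(C)C(=O)C[C@@H]1C(C)=C | starting material
2 | (5R,6S)‑2,6‑dimethyl‑5‑(prop‑1‑en‑2‑yl)cyclohex‑2‑en‑1‑one (trans‑6‑methylcarvone) | C1C=C(C)C(=O)[C@@H](C)[C@@H]1C(C)=C | intermediate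
3 | (5S,6R)‑6‑(hydroxymethyl)‑2,6‑dimethyl‑5‑(prop‑1‑en‑2‑yl)cyclohex‑2‑en‑1‑one (CH3 cis, CH2OH trans to isopropenyl) | C1C=C(C)C(=O)[C@@](C)(CO)[C@@H]1C(C)=C | intermediate
4 | (1R,6S)‑1,3‑dimethyl‑2‑oxo‑6‑(prop‑1‑en‑2‑yl)cyclohex‑3‑ene‑1‑carbaldehyde (CHO trans to isopropenyl) | C1C=C(C)C(=O)[C@@](C)(C=O)[C@@H]1C(C)=C | intermediate
5 | (trimethylsilyl)ketene | C[Si](C)(C)C=C=O | starting material
6 | 1‑hydroxy‑2‑(trimethylsilyl)‑11‑nordrim‑7‑ene‑3,9‑dione (5α‑H, 10β‑CH3; C1 and C2 not fixed; present as its iron alkoxide) | C1C=C(C)C(=O)[C@@]2(C)C(O)C([Si](C)(C)C)C(=O)C(C)(C)[C@H]12 | intermediate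
7 | 11‑nordrima‑1,7‑diene‑3,9‑dione (5α‑H, 10β‑CH3) | C1C=C(C)C(=O)[C@@]2(C)C=CC(=O)C(C)(C)[C@H]12 | intermediate
8 | 11‑nordrima‑1,7‑diene‑3,6,9‑trione (5α‑H, 10β‑CH3) | O=C1C=C(C)C(=O)[C@@]2(C)C=CC(=O)C(C)(C)[C@H]12 | intermediate
9 | 3β,6β‑dihydroxy‑11‑nordrima‑1,7‑dien‑9‑one | O[C@@H]1C=C(C)C(=O)[C@@]2(C)C=C[C@H](O)C(C)(C)[C@H]12 | intermediate
10 | 3β‑(tert‑butyldimethylsilyloxy)‑6β‑hydroxy‑11‑nordrima‑1,7‑dien‑9‑one | O[C@@H]1C=C(C)C(=O)[C@@]2(C)C=C[C@H](O[Si](C)(C)C(C)(C)C)C(C)(C)[C@H]12 | intermediate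
11 | 3β‑(tert‑butyldimethylsilyloxy)‑6β‑hydroxy‑8‑epi‑11‑nordriman‑9‑one (8β‑CH3) | O[C@@H]1C[C@H](C)C(=O)[C@@]2(C)CC[C@H](O[Si](C)(C)C(C)(C)C)C(C)(C)[C@H]12 | intermediate
12 | 3β‑(tert‑butyldimethylsilyloxy)‑6β‑hydroxy‑11‑nordriman‑9‑one (8α‑CH3) | O[C@@H]1C[C@@H](C)C(=O)[C@@]2(C)CC[C@H](O[Si](C)(C)C(C)(C)C)C(C)(C)[C@H]12 | intermediate
13 | 3β‑(tert‑butyldimethylsilyloxy)drim‑9(11)‑en‑6β‑ol | O[C@@H]1C[C@@H](C)C(=C)[C@@]2(C)CC[C@H](O[Si](C)(C)C(C)(C)C)C(C)(C)[C@H]12 | intermediate
14 | 3β‑(tert‑butyldimethylsilyloxy)‑9α,11‑epoxydriman‑6β‑ol | O[C@@H]1C[C@@H](C)[C@]3(CO3)[C@@]2(C)CC[C@H](O[Si](C)(C)C(C)(C)C)C(C)(C)[C@H]12 | intermediate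
15 | 3β‑(tert‑butyldimethylsilyloxy)‑13,14,15,16‑tetranorlabd‑11‑ene‑6β,9α‑diol | O[C@@H]1C[C@@H](C)[C@](O)(C=C)[C@@]2(C)CC[C@H](O[Si](C)(C)C(C)(C)C)C(C)(C)[C@H]12 | intermediate
16 | 3‑bromofuran‑2(5H)‑one | O=C1OCC=C1Br | starting material
17 | 12‑(9‑borabicyclo[3.3.1]nonan‑9‑yl)‑3β‑(tert‑butyldimethylsilyloxy)‑13,14,15,16‑tetranorlabdane‑6β,9α‑diol (written with free hydroxyls) | O[C@@H]1C[C@@H](C)[C@](O)(CCB3C4CCCC3CCC4)[C@@]2(C)CC[C@H](O[Si](C)(C)C(C)(C)C)C(C)(C)[C@H]12 | intermediate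
18 | 3β‑(tert‑butyldimethylsilyloxy)‑6β,9α‑dihydroxylabd‑13‑en‑16,15‑olide | O[C@@H]1C[C@@H](C)[C@](O)(CCC3=CCOC3=O)[C@@]2(C)CC[C@H](O[Si](C)(C)C(C)(C)C)C(C)(C)[C@H]12 | intermediate
19 | 6β‑acetoxy‑3β‑(tert‑butyldimethylsilyloxy)‑9α‑hydroxylabd‑13‑en‑16,15‑olide | CC(=O)O[C@@H]1C[C@@H](C)[C@](O)(CCC3=CCOC3=O)[C@@]2(C)CC[C@H](O[Si](C)(C)C(C)(C)C)C(C)(C)[C@H]12 | intermediate
20 | 6β‑acetoxy‑3β,9α‑dihydroxylabd‑13‑en‑16,15‑olide | CC(=O)O[C@@H]1C[C@@H](C)[C@](O)(CCC2=CCOC2=O)[C@@]2(C)CC[C@H](O)C(C)(C)[C@H]12 | target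

**Step count and risks**

Total step count: 14. Longest linear sequence: 14 steps, from 1 to 20.

Steps most likely to fail:

Step 4. The hindered tertiary radical may be reduced to the isopropyl group, or add at the silyl‑bearing ketene carbon, faster than it attacks the ketene carbonyl carbon; the enolate may also be protonated before it cyclises. The fallback makes the two ring A bonds one after the other by known reactions, sets out from 2 and comes back at 12. The enolate of 2 (LiN(i‑Pr)2, THF–DMPU) is alkylated anti to the isopropenyl group with 2‑(2‑iodoethyl)‑1,3‑dioxolane to give the dioxolane F1. Aqueous acid frees the aldehyde F2. Iron‑hydride HAT‑initiated reductive radical cyclisation of the isopropenyl group onto the aldehyde carbon (Fe(acac)3, PhSiH3, EtOH, 60 °C) closes ring A at C3–C4 and should give the carbinol F3 as a C3 epimer mixture. Dess–Martin oxidation gives the 3‑ketone F4. The γ‑oxidation of step 5 then gives the enedione F5, the Luche reduction of step 6 the 3β,6β‑diol F6, the silylation of step 7 the silyl ether F7, and hydrogenation with equilibration as in step 8 leads to 12.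

Step 11. Opening of the neopentyl‑type spiro‑epoxide at C11 by the ylide may be outrun by attack of the ylide as a base and isomerisation of the epoxide. The fallback sets out from 13 and comes back at 15. Dihydroxylation from the α face (OsO4 cat., N‑methylmorpholine N‑oxide) gives the 9α,11‑diol F8. Selective oxidation of the primary hydroxyl (TEMPO, PhI(OAc)2) gives the α‑hydroxy aldehyde F9. Wittig methylenation (Ph3P=CH2) then gives 15.

Step 9. Steric shielding of the C9 carbonyl by C8–CH3 and the quaternary C10 may make the basic ylide enolise the ketone instead of adding to it. The fallback sets out from 12 and comes back at 13. Addition of the small, weakly basic Me3SiCH2Li/CeCl3 reagent gives the β‑hydroxysilane F10 (either C9 epimer serves). Peterson elimination with KH then gives 13.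

**Further compounds**

F1 | step 4 | 6‑[2‑(1,3‑dioxolan‑2‑yl)ethyl]‑2,6‑dimethyl‑5‑(prop‑1‑en‑2‑yl)cyclohex‑2‑en‑1‑one (side chain trans, CH3 cis to isopropenyl) | C1C=C(C)C(=O)[C@@](C)(CCC2OCCO2)[C@@H]1C(C)=C
F2 | step 4 | 3‑[1,3‑dimethyl‑2‑oxo‑6‑(prop‑1‑en‑2‑yl)cyclohex‑3‑en‑1‑yl]propanal (same configuration as F1) | C1C=C(C)C(=O)[C@@](C)(CCC=O)[C@@H]1C(C)=C
F3 | step 4 | 3‑hydroxy‑11‑nordrim‑7‑en‑9‑one (5α‑H, 10β‑CH3; C3 epimers) | C1C=C(C)C(=O)[C@@]2(C)CCC(O)C(C)(C)[C@H]12
F4 | step 4 | 11‑nordrim‑7‑ene‑3,9‑dione | C1C=C(C)C(=O)[C@@]2(C)CCC(=O)C(C)(C)[C@H]12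
F5 | step 4 | 11‑nordrim‑7‑ene‑3,6,9‑trione | O=C1C=C(C)C(=O)[C@@]2(C)CCC(=O)C(C)(C)[C@H]12
F6 | step 4 | 3β,6β‑dihydroxy‑11‑nordrim‑7‑en‑9‑one | O[C@@H]1C=C(C)C(=O)[C@@]2(C)CC[C@H](O)C(C)(C)[C@H]12
F7 | step 4 | 3β‑(tert‑butyldimethylsilyloxy)‑6β‑hydroxy‑11‑nordrim‑7‑en‑9‑one | O[C@@H]1C=C(C)C(=O)[C@@]2(C)CC[C@H](O[Si](C)(C)C(C)(C)C)C(C)(C)[C@H]12
F8 | step 11 | 3β‑(tert‑butyldimethylsilyloxy)drimane‑6β,9α,11‑triol | O[C@@H]1C[C@@H](C)[C@](O)(CO)[C@@]2(C)CC[C@H](O[Si](C)(C)C(C)(C)C)C(C)(C)[C@H]12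
F9 | step 11 | 3β‑(tert‑butyldimethylsilyloxy)‑6β,9α‑dihydroxydriman‑11‑al | O[C@@H]1C[C@@H](C)[C@](O)(C=O)[C@@]2(C)CC[C@H](O[Si](C)(C)C(C)(C)C)C(C)(C)[C@H]12
F10 | step 9 | 3β‑(tert‑butyldimethylsilyloxy)‑11‑(trimethylsilyl)drimane‑6β,9‑diol (C9 epimers) | O[C@@H]1C[C@@H](C)C(O)(C[Si](C)(C)C)[C@@]2(C)CC[C@H](O[Si](C)(C)C(C)(C)C)C(C)(C)[C@H]12
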